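## Retrosynthetic overview
1. The last bond made is C6'–OOH. It comes from a templated singlet-oxygen ene reaction on the prenyl end of the (4S)-homoallylic alcohol, which sets C6' and moves the alkene to C7'=C8'.
2. The prenyl end comes from a terminal allyl group by cross-metathesis. The C4' carbinol comes from the E-enal by catalytic asymmetric allylboration, which sets C4'.
3. The E-enal comes from 4-allyloxy-5-methylcoumarin and methacrolein by cross-metathesis. The ether C–O bond comes from O-allylation of 4-hydroxy-5-methylcoumarin.
4. Rings: the benzene ring is bought. The pyranone ring is the only ring made, and it is closed first by Claisen condensation and lactonisation of 2'-hydroxy-6'-methylacetophenone with diethyl carbonate.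

Assumption: side-chain atoms are numbered C1' (OCH2) to C8' (=CH2), and TRIP, which is 3,3'-bis(2,4,6-triisopropylphenyl)-1,1'-binaphthyl-2,2'-diyl hydrogen phosphate, is taken in step 6 as whichever antipode is the matched acid for the (4S)-alcohol.

## Route

Step 1
Reactants: 1 2'-hydroxy-6'-methylacetophenone; 2 diethyl carbonate
Product: 4 4-hydroxy-5-methylcoumarin, via beta-keto ester 3 (not isolated)
Conditions: NaH (4 equiv), 2 (5 equiv), toluene, 110 °C, 4 h; then ice, 2 M HCl to pH 2, filter
Reagents that add atoms: none
Why: Claisen condensation of the ketone enolate with diethyl carbonate gives beta-keto ester 3, whose phenoxide closes the pyranone ring by lactonisation (the classical 4-hydroxycoumarin synthesis), and the methyl group ortho to the former acetyl carbon ends up at C5, with no stereocentre formed.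

Step 2
Reactants: 4 4-hydroxy-5-methylcoumarin; 5 allyl bromide
Product: 6 4-allyloxy-5-methylcoumarin
Conditions: K2CO3 (1.5 equiv), 5 (1.3 equiv), acetone, 56 °C, 8 h; wash with aq Na2CO3
Reagents that add atoms: none
Why: Williamson O-alkylation of the vinylogous carboxylate with a carbonate base in acetone favours the 4-O-allyl ether, the still acidic C3-allylated by-product is removed by the basic wash, and 56 °C is far below the Claisen rearrangement threshold of 4-allyloxycoumarins.

Step 3
Reactants: 6 4-allyloxy-5-methylcoumarin; 7 methacrolein
Product: 8 (2E)-2-methyl-4-[(5-methyl-2-oxo-2H-chromen-4-yl)oxy]but-2-enal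
Conditions: second-generation Hoveyda–Grubbs catalyst RuCl2(SIMes)(=CH-C6H4-2-OiPr) (5 mol%; SIMes = 1,3-dimesitylimidazolidin-2-ylidene), 7 (5 equiv), CH2Cl2, 40 °C, 16 h
Reagents that add atoms: none
Why: Olefin cross-metathesis of a terminal allyl (vinylogous) ester with the electron-poor 1,1-disubstituted partner methacrolein is selective for the hetero-coupled trisubstituted enal and gives the E isomer under thermodynamic control, which fixes the C2'=C3' geometry of the target.

Step 4
Reactants: 8 (2E)-enal; 9 allylboronic acid pinacol ester
Product: 11 4-{[(2E,4S)-4-hydroxy-3-methylhepta-2,6-dien-1-yl]oxy}-5-methylcoumarin, via pinacol borate ester 10 (not isolated)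
Conditions: (S)-3,3'-bis(2,4,6-triisopropylphenyl)-1,1'-binaphthyl-2,2'-diyl hydrogen phosphate [(S)-TRIP] (5 mol%), 9 (1.3 equiv), 4 Å MS, toluene/CH2Cl2 4:1, −30 °C, 24 h; then aq NH4Cl work-up
Reagents that add atoms: none
Why: Chiral-phosphoric-acid-catalysed allylboration runs through a closed chair transition state in which the acid hydrogen-bonds to the pseudo-axial boronate oxygen and the formyl hydrogen, and since the (R)-acid is known to send allyl to the Re face of aryl and alkenyl aldehydes, the (S)-acid attacks the Si face and sets C4' as S, while the lactone and vinylogous ester are inert to 9 at −30 °C.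

Step 5
Reactants: 11 (4S)-allyl carbinol; 12 2-methylbut-2-ene
Product: 13 4-{[(2E,4S)-4-hydroxy-3,7-dimethylocta-2,6-dien-1-yl]oxy}-5-methylcoumarin
Conditions: second-generation Grubbs catalyst RuCl2(=CHPh)(PCy3)(SIMes) (3 mol%), 12 (30 equiv)/CH2Cl2, sealed tube, 35 °C, 12 h
Reagents that add atoms: none
Why: Cross-metathesis with excess 2-methylbut-2-ene transfers an isopropylidene unit only to the monosubstituted alkene, because the trisubstituted C2'=C3' alkene and the coumarin C3=C4 bond do not enter the catalytic cycle, and the C4' carbinol is untouched.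

Step 6
Reactants: 13 (4S)-prenyl carbinol
Product: 14 4-{[(2E,4S,6S)-6-hydroperoxy-4-hydroxy-3,7-dimethylocta-2,7-dien-1-yl]oxy}-5-methylcoumarin (target)
Conditions: O2 (1 atm, slow stream), 5,10,15,20-tetrakis(pentafluorophenyl)porphyrin (0.5 mol%), the matched enantiomer of TRIP (1.2 equiv, recovered), 4 Å MS, toluene (0.02 M), −60 °C, 525 nm LED, to about 90% conversion; direct cold silica chromatography
Reagents that add atoms: dioxygen (reacts as singlet oxygen), O=O
Why: Proposed new method: a hydrogen-bond-relay Schenck ene reaction in which the phosphoric acid accepts a hydrogen bond from the C4' hydroxyl at P=O and donates its P–OH proton to the trailing oxygen of the perepoxide-like transition state, so that singlet oxygen is drawn to the alkene face that carries C4', which for the (4S)-alcohol in its allylic-strain-minimised conformer (C3' anti to C6', carbinol H over the alkene, the bulky acid-bound OH pointing outward) is the Si face of C6' and gives the C6'–O bond as 6S (1,3-anti, whereas a direct OH-to-oxygen contact needs the OH inside and would give the syn epimer), while no C5'–H is aligned on the attacked face and the proton relay polarises positive charge onto tertiary C7', so that only a C7' methyl hydrogen is transferred (secondary hydroperoxide plus isopropenyl group), and the C2'=C3' alkene flanked by two allylic oxygens reacts much more slowly; the closest known reaction types are the hydroxy-directed threo-selective Schenck ene reaction of chiral allylic alcohols and the alkali-cation-steered regioselective photooxygenation of 2-methyl-2-alkenes inside zeolites, neither of which has been shown with a Brønsted acid template or for 1,3-induction from a homoallylic alcohol.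

## Compound list
1 | 2'-hydroxy-6'-methylacetophenone | CC(=O)c1c(C)cccc1O | starting material
2 | diethyl carbonate | CCOC(=O)OCC | starting material
3 | ethyl 3-(2-hydroxy-6-methylphenyl)-3-oxopropanoate | CCOC(=O)CC(=O)c1c(C)cccc1O | intermediate
4 | 4-hydroxy-5-methyl-2H-chromen-2-one | Cc1cccc2oc(=O)cc(O)c12 | intermediate
5 | allyl bromide | C=CCBr | starting material
6 | 5-methyl-4-(prop-2-en-1-yloxy)-2H-chromen-2-one | C=CCOc1cc(=O)oc2cccc(C)c12 | intermediate
7 | methacrolein | C=C(C)C=O | starting material
8 | (2E)-2-methyl-4-[(5-methyl-2-oxo-2H-chromen-4-yl)oxy]but-2-enal | O=C/C(C)=C/COc1cc(=O)oc2cccc(C)c12 | intermediate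
9 | allylboronic acid pinacol ester | C=CCB1OC(C)(C)C(C)(C)O1 | starting material
10 | (2E,4S)-3-methyl-1-[(5-methyl-2-oxo-2H-chromen-4-yl)oxy]hepta-2,6-dien-4-yl pinacol borate | C=CC[C@H](OB1OC(C)(C)C(C)(C)O1)/C(C)=C/COc1cc(=O)oc2cccc(C)c12 | intermediate
11 | 4-{[(2E,4S)-4-hydroxy-3-methylhepta-2,6-dien-1-yl]oxy}-5-methyl-2H-chromen-2-one | C=CC[C@H](O)/C(C)=C/COc1cc(=O)oc2cccc(C)c12 | intermediate
12 | 2-methylbut-2-ene | CC=C(C)C | starting material
13 | 4-{[(2E,4S)-4-hydroxy-3,7-dimethylocta-2,6-dien-1-yl]oxy}-5-methyl-2H-chromen-2-one | CC(C)=CC[C@H](O)/C(C)=C/COc1cc(=O)oc2cccc(C)c12 | intermediate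
14 | 4-{[(2E,4S,6S)-6-hydroperoxy-4-hydroxy-3,7-dimethylocta-2,7-dien-1-yl]oxy}-5-methyl-2H-chromen-2-one | C=C(C)[C@H](C[C@H](O)/C(C)=C/COc1cc(=O)oc2cccc(C)c12)OO | target

## Step count
- Total steps: 6.
- Longest linear sequence: 6 (1 to 14).

## Three steps most likely to fail

**Step 6 (the new reaction).**
- Risks:
  - The lactone carbonyl may compete with the C4' hydroxyl for the acid.
  - An "inside" acid–alcohol complex would deliver the syn epimer.
  - The C4' hydroxyl may trap the polarised perepoxide and give a tetrahydrofuran.
  - The acid may induce Hock cleavage of the product.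
- Fallback with known chemistry, setting out from 13 and coming back at 14: give up stereocontrol in the C–O bond formation and separate instead. The ordinary dye-sensitised Schenck ene reaction (tetraphenylporphyrin, O2, CH2Cl2, 0 °C, visible light) attacks only the electron-rich C6'=C7' alkene. It gives 14 together with two isomers. One is the C6' epimer 4-{[(2E,4S,6R)-6-hydroperoxy-4-hydroxy-3,7-dimethylocta-2,7-dien-1-yl]oxy}-5-methyl-2H-chromen-2-one F1. The other is the tertiary regioisomer 4-{[(2E,4S,5E)-7-hydroperoxy-4-hydroxy-3,7-dimethylocta-2,5-dien-1-yl]oxy}-5-methyl-2H-chromen-2-one F2. Flash chromatography removes F2. Semi-preparative normal-phase HPLC separates 14 from F1, and 14 is identified by comparison with the NMR data of the natural product.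

**Step 2 (ambident nucleophile).**
- Risks: C3-allylation and double allylation compete with O-alkylation, and the peri 5-methyl group hinders O4.
- Fallback, setting out from 4 and coming back at 6: reverse the polarity of the ether bond formation so that the coumarin is the electrophile. POCl3 with benzyltriethylammonium chloride in MeCN at 80 °C converts 4 into 4-chloro-5-methyl-2H-chromen-2-one F3. Sodium allyloxide (allyl alcohol, NaH, THF, 0 °C) then displaces chloride by addition–elimination at C4. This can only give the O-linked ether 6.

**Step 4 (enantioselectivity).**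
- Risks: the enal is alpha-branched, and its coumarin carbonyl may compete for the catalyst.
- Fallback, setting out from 8 and coming back at 11: replace asymmetric catalysis by racemic addition plus resolution. Barbier allylation of 8 with allyl bromide 5 and zinc dust in THF/saturated aq NH4Cl gives racemic 4-{[(2E)-4-hydroxy-3-methylhepta-2,6-dien-1-yl]oxy}-5-methyl-2H-chromen-2-one F4. Sharpless kinetic resolution follows (Ti(OiPr)4, D-(−)-diisopropyl tartrate, tert-butyl hydroperoxide 0.6 equiv, 4 Å MS, CH2Cl2, −20 °C). It epoxidises the fast-reacting (R)-enantiomer to the erythro epoxy alcohol 4-({(2R,3R)-3-[(1R)-1-hydroxybut-3-en-1-yl]-3-methyloxiran-2-yl}methoxy)-5-methyl-2H-chromen-2-one F5. The (S)-alcohol 11 is left in high ee (at most 50% yield) and is separated on silica.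

## Further compounds
F1 | step 6 | 4-{[(2E,4S,6R)-6-hydroperoxy-4-hydroxy-3,7-dimethylocta-2,7-dien-1-yl]oxy}-5-methyl-2H-chromen-2-one | C=C(C)[C@@H](C[C@H](O)/C(C)=C/COc1cc(=O)oc2cccc(C)c12)OO
F2 | step 6 | 4-{[(2E,4S,5E)-7-hydroperoxy-4-hydroxy-3,7-dimethylocta-2,5-dien-1-yl]oxy}-5-methyl-2H-chromen-2-one | CC(C)(OO)/C=C/[C@H](O)/C(C)=C/COc1cc(=O)oc2cccc(C)c12
F3 | step 2 | 4-chloro-5-methyl-2H-chromen-2-one | Cc1cccc2oc(=O)cc(Cl)c12
F4 | step 4 | racemic 4-{[(2E)-4-hydroxy-3-methylhepta-2,6-dien-1-yl]oxy}-5-methyl-2H-chromen-2-one | C=CCC(O)/C(C)=C/COc1cc(=O)oc2cccc(C)c12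
F5 | step 4 | 4-({(2R,3R)-3-[(1R)-1-hydroxybut-3-en-1-yl]-3-methyloxiran-2-yl}methoxy)-5-methyl-2H-chromen-2-one | C=CC[C@@H](O)[C@@]1(C)O[C@@H]1COc1cc(=O)oc2cccc(C)c12
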